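**Retrosynthetic overview**

1. Numbering used below: C10 = quaternary C(Me)(vinyl), C5 = CH carrying the acrylic acid, C6 = lactone CH–O, C7 = lactone CH, C8 = CH–O-tigloyl, C9 = CH2, C12 = lactone C=O. Target 19 ⇐ tert-butyl ester 18 (acid freed last).
2. Key disconnection, a C–O one: both C12–O bonds of the α-methylene lactone. 18 ⇐ trans-2-isopropenylcyclohexanol 15 by a one-flask allylic C–H oxidative lactonisation (the lactone is the second and last ring).
3. 15 ⇐ acyclic aldehyde 14 by intramolecular carbonyl-ene reaction (C6–C7 bond; the cyclohexane is the first ring; C6 and C7 are set by C5 and by the C8 tiglate).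
4. 14 ⇐ allylic itaconate 10 by enantioselective boron Ireland–Claisen rearrangement (C5–C10, the tertiary/quaternary pair), then CO2H → CHO.
5. 10 ⇐ diol 5 + itaconic anhydride 6 + tigloyl chloride 9 (ester C–O bonds); 5 ⇐ prenal 3 + methyl 3-methylbut-2-enoate 1 by asymmetric vinylogous aldol (sets C8).

Assumption: the named antipode of each chiral reagent (bisphosphoramide in step 2, bromoborane in step 7) is taken to be the one that gives the drawn sense of induction; the mirror-image reagents are equally available.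

**Route**

Step 1
Reactants: 1 methyl 3-methylbut-2-enoate
Product: 2 tert-butyl{[(1Z)-1-methoxy-3-methylbuta-1,3-dien-1-yl]oxy}dimethylsilane
Conditions: LiN(i-Pr)2, THF/DMPU, −78 °C; t-BuMe2SiCl, −78 → 0 °C
Reagents that add atoms: tert-butyldimethylsilyl chloride, CC(C)(C)[Si](C)(C)Cl
Why: Kinetic γ-deprotonation of the senecioate and O-silylation of the extended lithium dienolate (silyl ketene acetal formation); no stereocentre is formed and the ketene-acetal geometry is lost in step 2.

Step 2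
Reactants: 2 tert-butyl{[(1Z)-1-methoxy-3-methylbuta-1,3-dien-1-yl]oxy}dimethylsilane; 3 3-methylbut-2-enal (prenal)
Product: 4 methyl (2E,5R)-5-hydroxy-3,7-dimethylocta-2,6-dienoate
Conditions: SiCl4 (1.1 equiv), (R,R)-N,N′-bis[(11bR)-3,5-dimethyl-4-oxido-3,5-dihydro-4H-dinaphtho[2,1-d:1′,2′-f][1,3,2]diazaphosphepin-4-yl]-N,N′-dimethylpentane-1,5-diamine (2 mol %), i-Pr2NEt (10 mol %), CH2Cl2, −78 °C; aq. NaHCO3/KF
Reagents that add atoms: none
Why: Lewis-base-activated SiCl4 vinylogous Mukaiyama aldol reaction: the dienolate reacts only at its γ-carbon to give the E-enoate, and the chiral phosphoramide-bound silicon cation shields one face of prenal so that Re-face attack sets the C8 carbinol (5R in 4).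

Step 3
Reactants: 4 methyl (2E,5R)-5-hydroxy-3,7-dimethylocta-2,6-dienoate
Product: 5 (2E,5R)-3,7-dimethylocta-2,6-diene-1,5-diol
Conditions: i-Bu2AlH (3.3 equiv), CH2Cl2, −78 → 0 °C; aq. KNaC4H4O6
Reagents that add atoms: none
Why: 1,2-Reduction of the conjugated ester to the allylic alcohol by the electrophilic aluminium hydride, leaving both trisubstituted alkenes and the C8 centre untouched.

Step 4
Reactants: 5 (2E,5R)-3,7-dimethylocta-2,6-diene-1,5-diol; 6 itaconic anhydride
Product: 7 4-{[(2E,5R)-5-hydroxy-3,7-dimethylocta-2,6-dien-1-yl]oxy}-2-methylidene-4-oxobutanoic acid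
Conditions: 6 (1.0 equiv), toluene, 50 °C, no base
Reagents that add atoms: none
Why: Alcoholysis of the cyclic anhydride: the unhindered primary allylic hydroxyl reacts faster than the secondary one and attacks the non-conjugated carbonyl, giving the 4-ester with the acrylic acid free, and leaving out amine base avoids itaconate-to-citraconate isomerisation.

Step 5
Reactants: 7 4-{[(2E,5R)-5-hydroxy-3,7-dimethylocta-2,6-dien-1-yl]oxy}-2-methylidene-4-oxobutanoic acid
Product: 8 1-tert-butyl 4-[(2E,5R)-5-hydroxy-3,7-dimethylocta-2,6-dien-1-yl] 2-methylidenebutanedioate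
Conditions: Cl3CC(=NH)Ot-Bu (2 equiv), cyclohexane/CH2Cl2, 23 °C
Reagents that add atoms: tert-butyl 2,2,2-trichloroacetimidate, CC(C)(C)OC(=N)C(Cl)(Cl)Cl
Why: Imidate O-alkylation (tert-butyl ester formation): the carboxylic acid protonates the imidate and is tert-butylated, whereas the secondary alcohol, which would need a strong Lewis acid, is not.

Step 6
Reactants: 8 1-tert-butyl 4-[(2E,5R)-5-hydroxy-3,7-dimethylocta-2,6-dien-1-yl] 2-methylidenebutanedioate; 9 (2E)-2-methylbut-2-enoyl chloride (tigloyl chloride)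
Product: 10 1-tert-butyl 4-[(2E,5R)-3,7-dimethyl-5-{[(2E)-2-methylbut-2-enoyl]oxy}octa-2,6-dien-1-yl] 2-methylidenebutanedioate
Conditions: 9 (1.5 equiv), pyridine, 4-(dimethylamino)pyridine (10 mol %), CH2Cl2, 0 → 23 °C
Reagents that add atoms: none
Why: Nucleophile-catalysed acylation of the secondary allylic alcohol with retention at C8; pyridine instead of a trialkylamine avoids vinylketene formation and so keeps the E (tiglate) geometry.

Step 7
Reactants: 10 1-tert-butyl 4-[(2E,5R)-3,7-dimethyl-5-{[(2E)-2-methylbut-2-enoyl]oxy}octa-2,6-dien-1-yl] 2-methylidenebutanedioate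
Product: 12 (2R,3S,5R)-2-[3-(tert-butoxy)-3-oxoprop-1-en-2-yl]-3-ethenyl-3,7-dimethyl-5-{[(2E)-2-methylbut-2-enoyl]oxy}oct-6-enoic acid, via boron ketene acetal 11 (not isolated)
Conditions: (4R,5R)-2-bromo-1,3-bis[3,5-bis(trifluoromethyl)benzenesulfonyl]-4,5-diphenyl-1,3,2-diazaborolidine (1.3 equiv), Et3N (1.5 equiv), toluene/hexane, −78 °C; then −20 → 4 °C, 72 h; aq. work-up
Reagents that add atoms: (4R,5R)-2-bromo-1,3-bis[3,5-bis(trifluoromethyl)benzenesulfonyl]-4,5-diphenyl-1,3,2-diazaborolidine, BrB1N(S(=O)(=O)c2cc(cc(c2)C(F)(F)F)C(F)(F)F)[C@H](c2ccccc2)[C@@H](c2ccccc2)N1S(=O)(=O)c1cc(cc(c1)C(F)(F)F)C(F)(F)F (its boron unit is in 11 only; no atom of it stays in 12)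
Why: Enantioselective boron-enolate Ireland–Claisen rearrangement: soft enolisation of the doubly activated CH2 (the tiglate has no α-hydrogen) gives the ketene acetal with the acrylate-bearing carbon cis to the allyloxy oxygen, which with the E-olefin rearranges through a chair (C9 chain equatorial, methyl axial) that fixes the C5/C10 relationship, while the C2-symmetric sulfonamide ligand selects the enolate face independently of the remote C8 centre (2R,3S in 12).

Step 8
Reactants: 12 (2R,3S,5R)-2-[3-(tert-butoxy)-3-oxoprop-1-en-2-yl]-3-ethenyl-3,7-dimethyl-5-{[(2E)-2-methylbut-2-enoyl]oxy}oct-6-enoic acid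
Product: 14 tert-butyl 2-[(2R,3S,5R)-3-ethenyl-3,7-dimethyl-5-{[(2E)-2-methylbut-2-enoyl]oxy}-1-oxooct-6-en-2-yl]prop-2-enoate, via acid chloride 13 (not isolated)
Conditions: Me2C=C(Cl)NMe2 (1.1 equiv), CH2Cl2, 0 °C; then LiAlH(Ot-Bu)3 (1.05 equiv), THF, −78 °C
Reagents that add atoms: 1-chloro-N,N,2-trimethylprop-1-en-1-amine, CC(C)=C(Cl)N(C)C (its chlorine is in 13 only; no atom of it stays in 14)
Why: Neutral acid-chloride formation with the α-chloroenamine, then partial reduction of the acid chloride to the aldehyde by the hindered alkoxyaluminium hydride; the esters and the acrylate are inert at −78 °C and the base-free conditions preserve the C5 centre.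

Step 9
Reactants: 14 tert-butyl 2-[(2R,3S,5R)-3-ethenyl-3,7-dimethyl-5-{[(2E)-2-methylbut-2-enoyl]oxy}-1-oxooct-6-en-2-yl]prop-2-enoate
Product: 15 tert-butyl 2-[(1R,2S,4R,5S,6R)-2-ethenyl-6-hydroxy-2-methyl-4-{[(2E)-2-methylbut-2-enoyl]oxy}-5-(prop-1-en-2-yl)cyclohexyl]prop-2-enoate
Conditions: Sc(OTf)3 (10 mol %), CH2Cl2, −78 → −40 °C
Reagents that add atoms: none
Why: Intramolecular carbonyl-ene reaction (the citronellal-to-isopulegol cyclisation) through a chair transition state with the C5 side chain, the forming C6–O bond and the C7 isopropenyl all equatorial, which sets C6 and C7 all-trans to C5; the allylic C8 ester sits axial to avoid 1,3-allylic strain with the alkene methyl, exactly as the target requires.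

Step 10
Reactants: 15 tert-butyl 2-[(1R,2S,4R,5S,6R)-2-ethenyl-6-hydroxy-2-methyl-4-{[(2E)-2-methylbut-2-enoyl]oxy}-5-(prop-1-en-2-yl)cyclohexyl]prop-2-enoate
Product: 18 tert-butyl 2-[(3aR,4R,6S,7R,7aR)-6-ethenyl-6-methyl-4-{[(2E)-2-methylbut-2-enoyl]oxy}-3-methylidene-2-oxooctahydro-1-benzofuran-7-yl]prop-2-enoate, via allylic alcohol 16 (not isolated), via lactol 17 (not isolated)
Conditions: SeO2 (10 mol %), 2,2,6,6-tetramethylpiperidin-1-oxyl (10 mol %), PhI(OAc)2 (3.3 equiv), H2O (3 equiv), CH2Cl2, 23 °C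
Reagents that add atoms: water, O
Why: Proposed new method: a dual-catalytic dehydrogenative allylic C–H lactonisation in which one terminal oxidant, PhI(OAc)2, drives two cycles: SeO2 hydroxylates the isopropenyl methyl by ene reaction and [2,3]-sigmatropic shift (CH3 is preferred over the tertiary C7–H) and is regenerated from divalent selenium by the iodane, while the oxoammonium form of the nitroxyl, which oxidises the new primary allylic alcohol far faster than the hindered secondary C6–OH, takes 16 to the enal that closes onto C6–OH as lactol 17 and then to the lactone, so both C12–O bonds and the lactone ring form without touching a stereocentre; the closest known reactions are SeO2/t-BuOOH allylic hydroxylation and nitroxyl/PhI(OAc)2 oxidative lactonisation of 1,4-diols.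

Step 11
Reactants: 18 tert-butyl 2-[(3aR,4R,6S,7R,7aR)-6-ethenyl-6-methyl-4-{[(2E)-2-methylbut-2-enoyl]oxy}-3-methylidene-2-oxooctahydro-1-benzofuran-7-yl]prop-2-enoate
Product: 19 2-[(3aR,4R,6S,7R,7aR)-6-ethenyl-6-methyl-4-{[(2E)-2-methylbut-2-enoyl]oxy}-3-methylidene-2-oxooctahydro-1-benzofuran-7-yl]prop-2-enoic acid (target)
Conditions: CF3CO2H/CH2Cl2 (1:4), 0 → 23 °C
Reagents that add atoms: none
Why: Acidolysis of the tert-butyl ester (E1 loss of isobutene) frees the acrylic acid; the tiglate, the α-methylene lactone and the vinyl group are stable to anhydrous acid and no stereocentre is involved.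

**Compound list**

1 | methyl 3-methylbut-2-enoate | COC(=O)C=C(C)C | starting material
2 | tert-butyl{[(1Z)-1-methoxy-3-methylbuta-1,3-dien-1-yl]oxy}dimethylsilane (major ketene-acetal isomer drawn) | CO/C(O[Si](C)(C)C(C)(C)C)=C/C(C)=C | intermediate
3 | 3-methylbut-2-enal (prenal) | CC(C)=CC=O | starting material
4 | methyl (2E,5R)-5-hydroxy-3,7-dimethylocta-2,6-dienoate | COC(=O)/C=C(\C)C[C@@H](O)C=C(C)C | intermediate
5 | (2E,5R)-3,7-dimethylocta-2,6-diene-1,5-diol | OC/C=C(\C)C[C@@H](O)C=C(C)C | intermediate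
6 | itaconic anhydride (3-methylideneoxolane-2,5-dione) | C=C1CC(=O)OC1=O | starting material
7 | 4-{[(2E,5R)-5-hydroxy-3,7-dimethylocta-2,6-dien-1-yl]oxy}-2-methylidene-4-oxobutanoic acid | OC(=O)C(=C)CC(=O)OC/C=C(\C)C[C@@H](O)C=C(C)C | intermediate
8 | 1-tert-butyl 4-[(2E,5R)-5-hydroxy-3,7-dimethylocta-2,6-dien-1-yl] 2-methylidenebutanedioate | CC(C)(C)OC(=O)C(=C)CC(=O)OC/C=C(\C)C[C@@H](O)C=C(C)C | intermediate
9 | (2E)-2-methylbut-2-enoyl chloride (tigloyl chloride) | C/C=C(\C)C(Cl)=O | starting material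
10 | 1-tert-butyl 4-[(2E,5R)-3,7-dimethyl-5-{[(2E)-2-methylbut-2-enoyl]oxy}octa-2,6-dien-1-yl] 2-methylidenebutanedioate | CC(C)(C)OC(=O)C(=C)CC(=O)OC/C=C(\C)C[C@@H](OC(=O)/C(C)=C/C)C=C(C)C | intermediate
11 | boron ketene acetal of 10: tert-butyl (3Z)-4-{[(4R,5R)-1,3-bis[3,5-bis(trifluoromethyl)benzenesulfonyl]-4,5-diphenyl-1,3,2-diazaborolidin-2-yl]oxy}-4-{[(2E,5R)-3,7-dimethyl-5-{[(2E)-2-methylbut-2-enoyl]oxy}octa-2,6-dien-1-yl]oxy}-2-methylidenebut-3-enoate | CC(C)(C)OC(=O)C(=C)/C=C(\OC/C=C(\C)C[C@@H](OC(=O)/C(C)=C/C)C=C(C)C)OB1N(S(=O)(=O)c2cc(cc(c2)C(F)(F)F)C(F)(F)F)[C@H](c2ccccc2)[C@@H](c2ccccc2)N1S(=O)(=O)c1cc(cc(c1)C(F)(F)F)C(F)(F)F | intermediate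
12 | (2R,3S,5R)-2-[3-(tert-butoxy)-3-oxoprop-1-en-2-yl]-3-ethenyl-3,7-dimethyl-5-{[(2E)-2-methylbut-2-enoyl]oxy}oct-6-enoic acid | C=C[C@](C)(C[C@@H](OC(=O)/C(C)=C/C)C=C(C)C)[C@@H](C(=O)O)C(=C)C(=O)OC(C)(C)C | intermediate
13 | acid chloride of 12: (2R,3S,5R)-2-[3-(tert-butoxy)-3-oxoprop-1-en-2-yl]-3-ethenyl-3,7-dimethyl-5-{[(2E)-2-methylbut-2-enoyl]oxy}oct-6-enoyl chloride | C=C[C@](C)(C[C@@H](OC(=O)/C(C)=C/C)C=C(C)C)[C@@H](C(Cl)=O)C(=C)C(=O)OC(C)(C)C | intermediate
14 | tert-butyl 2-[(2R,3S,5R)-3-ethenyl-3,7-dimethyl-5-{[(2E)-2-methylbut-2-enoyl]oxy}-1-oxooct-6-en-2-yl]prop-2-enoate | C=C[C@](C)(C[C@@H](OC(=O)/C(C)=C/C)C=C(C)C)[C@@H](C=O)C(=C)C(=O)OC(C)(C)C | intermediate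
15 | tert-butyl 2-[(1R,2S,4R,5S,6R)-2-ethenyl-6-hydroxy-2-methyl-4-{[(2E)-2-methylbut-2-enoyl]oxy}-5-(prop-1-en-2-yl)cyclohexyl]prop-2-enoate | C=C[C@]1(C)C[C@@H](OC(=O)/C(C)=C/C)[C@@H](C(C)=C)[C@H](O)[C@H]1C(=C)C(=O)OC(C)(C)C | intermediate
16 | tert-butyl 2-[(1R,2S,4R,5S,6R)-2-ethenyl-6-hydroxy-5-(3-hydroxyprop-1-en-2-yl)-2-methyl-4-{[(2E)-2-methylbut-2-enoyl]oxy}cyclohexyl]prop-2-enoate | C=C[C@]1(C)C[C@@H](OC(=O)/C(C)=C/C)[C@@H](C(=C)CO)[C@H](O)[C@H]1C(=C)C(=O)OC(C)(C)C | intermediate
17 | tert-butyl 2-[(3aR,4R,6S,7R,7aR)-6-ethenyl-2-hydroxy-6-methyl-4-{[(2E)-2-methylbut-2-enoyl]oxy}-3-methylideneoctahydro-1-benzofuran-7-yl]prop-2-enoate (lactol, both C2 epimers) | C=C[C@]1(C)C[C@@H](OC(=O)/C(C)=C/C)[C@H]2C(=C)C(O)O[C@@H]2[C@H]1C(=C)C(=O)OC(C)(C)C | intermediate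
18 | tert-butyl 2-[(3aR,4R,6S,7R,7aR)-6-ethenyl-6-methyl-4-{[(2E)-2-methylbut-2-enoyl]oxy}-3-methylidene-2-oxooctahydro-1-benzofuran-7-yl]prop-2-enoate | C=C[C@]1(C)C[C@@H](OC(=O)/C(C)=C/C)[C@H]2C(=C)C(=O)O[C@@H]2[C@H]1C(=C)C(=O)OC(C)(C)C | intermediate
19 | 2-[(3aR,4R,6S,7R,7aR)-6-ethenyl-6-methyl-4-{[(2E)-2-methylbut-2-enoyl]oxy}-3-methylidene-2-oxooctahydro-1-benzofuran-7-yl]prop-2-enoic acid (CNP0256928.1) | C=C[C@]1(C)C[C@@H](OC(=O)/C(C)=C/C)[C@H]2C(=C)C(=O)O[C@@H]2[C@H]1C(=C)C(=O)O | target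

**Step count and risk**

Total: 11 steps. Longest linear sequence: 11 steps (1 to 19); 3, 6 and 9 enter as purchased building blocks.

The three steps most likely to fail:

Step 10 (the proposed new step). The two catalytic cycles may not mesh: the iodane may fail to turn over selenium, or the nitroxyl may oxidise the C6 alcohol to the ketone before the slow C–H hydroxylation has happened. The fallback uses known chemistry and decouples the two oxidations. It sets out from 15: SeO2 (30 mol %)/t-BuOOH in CH2Cl2 at 23 °C gives allylic alcohol 16, which is now isolated. MnO2 in CH2Cl2 then takes 16 through lactol 17 to lactone 18, where the route is rejoined. New compounds: none F0.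

Step 7. The itaconate-type ester is a new substrate class for the boron Ireland–Claisen rearrangement, so enolate geometry (hence the C5/C10 relationship) and the level of reagent control are uncertain. The fallback gives up reagent control and uses the C8 centre for separation instead. It sets out from 10: a conventional Ireland–Claisen rearrangement (LiN(i-Pr)2, Me3SiCl/Et3N, THF, −78 → 23 °C) proceeds through the trimethylsilyl ketene acetal F1. It gives 12 together with the C5/C10-antipodal acid F2. Because C8 is already a single enantiomer these two are diastereomers and are separated by chromatography, and pure 12 rejoins the route at step 8.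

Step 9. The Lewis acid could ionise the allylic tiglate, or the chair with methyl and tiglate 1,3-diaxial could lose to another transition state. The fallback reverses the polarity of the ring closure and uses no Lewis acid. It sets out from 14: ene-type allylic chlorination of the prenyl terminus (N-chlorosuccinimide, PhSeCl 10 mol %, CH2Cl2) gives the transposed secondary allylic chloride F3. CrCl2 (THF, 0 °C) converts F3 into an allylchromium species that adds to the aldehyde through its γ-carbon (intramolecular Nozaki–Hiyama allylation, chair transition state). This delivers the same trans-2-isopropenylcyclohexanol 15, where the route is rejoined. The known weakness of this fallback is possible 1,4-elimination of the tiglate from the allylchromium species, which the low temperature and the fast six-membered ring closure are meant to outrun.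

Further compounds
F1 | step 7 | trimethylsilyl ketene acetal of 10: tert-butyl (3E)-4-{[(2E,5R)-3,7-dimethyl-5-{[(2E)-2-methylbut-2-enoyl]oxy}octa-2,6-dien-1-yl]oxy}-2-methylidene-4-[(trimethylsilyl)oxy]but-3-enoate | CC(C)(C)OC(=O)C(=C)/C=C(\OC/C=C(\C)C[C@@H](OC(=O)/C(C)=C/C)C=C(C)C)O[Si](C)(C)C
F2 | step 7 | (2S,3R,5R)-2-[3-(tert-butoxy)-3-oxoprop-1-en-2-yl]-3-ethenyl-3,7-dimethyl-5-{[(2E)-2-methylbut-2-enoyl]oxy}oct-6-enoic acid | C=C[C@@](C)(C[C@@H](OC(=O)/C(C)=C/C)C=C(C)C)[C@H](C(=O)O)C(=C)C(=O)OC(C)(C)C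
F3 | step 9 | tert-butyl 2-[(2R,3S,5R)-6-chloro-3-ethenyl-3,7-dimethyl-5-{[(2E)-2-methylbut-2-enoyl]oxy}-1-oxooct-7-en-2-yl]prop-2-enoate (both epimers at the chlorine-bearing carbon) | C=C[C@](C)(C[C@@H](OC(=O)/C(C)=C/C)C(Cl)C(C)=C)[C@@H](C=O)C(=C)C(=O)OC(C)(C)C
F0 | step 10 | none | none
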